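**Strategy.** Ring B is grown, not attached. It carries oxygen at C2', C4' and C5' (C2' and C5' para to each other) and hydrogen at C3' and C6'. That pattern is what remains when a 2,4-bis(silyloxy)furan adds across a terminal alkyne on chromone C2 and the oxygen bridge of the adduct opens. One operation should therefore form C1'–C2' and C5'–C6', close ring B, place all three ring B oxygens and deliver the oxidation-prone hydroxyhydroquinone partly silylated. The precursor is the complete ring A/ring C unit, 2-ethynyl-5,7-bis(methoxymethoxy)-3,6,8-triprenylchromone, assembled from 2,4,6-trihydroxyacetophenone by C-prenylation, an oxalate chromone synthesis and one-carbon homologation of the C2 aldehyde.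

Key step: step 9

Assumption: the target has no stereocentre; the stereocentres of the transient hemiketal 8 and of the cycloadduct 16 form without control and are erased within the same step.

Step 1
Reactants: 1 2,4,6-trihydroxyacetophenone; 2 prenyl bromide (1-bromo-3-methylbut-2-ene)
Product: 3 3,5-diprenyl-2,4,6-trihydroxyacetophenone
Conditions: 2 (2.2 equiv), 10% aq KOH, 0 °C → rt
Reagents that add atoms: none
Why: C-alkylation of the ambident acylphloroglucinol phenoxide, for which aqueous alkali favours attack through carbon at the two free ring positions C3 and C5, is an established C-prenylation; the diprenyl compound should be separable by chromatography from mono- and gem-dialkylated material.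

Step 2
Reactants: 3 3,5-diprenyl-2,4,6-trihydroxyacetophenone
Product: 4 1-[2-hydroxy-4,6-bis(methoxymethoxy)-3,5-bis(3-methylbut-2-en-1-yl)phenyl]ethan-1-one
Conditions: MOMCl (2.3 equiv), i-Pr2NEt, CH2Cl2, 0 °C → rt
Reagents that add atoms: chloromethyl methyl ether, COCCl
Why: O-alkylation (acetal formation) should stop at the bis-ether, because the para hydroxyl and one of the two equivalent ortho hydroxyls react while the remaining one is deactivated by its hydrogen bond to the acetyl carbonyl.

Step 3
Reactants: 4 1-[2-hydroxy-4,6-bis(methoxymethoxy)-3,5-bis(3-methylbut-2-en-1-yl)phenyl]ethan-1-one; 2 prenyl bromide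
Product: 5 1-[2-hydroxy-4,6-bis(methoxymethoxy)-3,5-bis(3-methylbut-2-en-1-yl)phenyl]-5-methylhex-4-en-1-one
Conditions: LiN(i-Pr)2 (2.2 equiv), THF, −78 °C; 2 (1.05 equiv), −78 → 0 °C; AcOH
Reagents that add atoms: none
Why: Enolate alkylation of the phenoxide–enolate dianion, in which the lithium phenoxide is inert at low temperature and the methyl-ketone enolate carbon displaces the allylic bromide by SN2, installs the carbon that becomes C3 together with its prenyl group.

Step 4
Reactants: 5 1-[2-hydroxy-4,6-bis(methoxymethoxy)-3,5-bis(3-methylbut-2-en-1-yl)phenyl]-5-methylhex-4-en-1-one; 6 diethyl oxalate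
Product: 9 ethyl 5,7-bis(methoxymethoxy)-3,6,8-tris(3-methylbut-2-en-1-yl)-4-oxo-4H-chromene-2-carboxylate, via open-chain 2,4-dioxo ester 7 (not isolated), via cyclic hemiketal 8 (not isolated)
Conditions: LiN(SiMe3)2 (3.3 equiv), THF, −78 °C; 6 (1.5 equiv), −78 → 0 °C; AcOH; then TsOH·H2O (cat.), PhMe, 4 Å MS, 50 °C
Reagents that add atoms: none
Why: Crossed Claisen condensation of the ketone enolate with non-enolizable diethyl oxalate, then acid-catalysed hemiketalization at the highly electrophilic α-keto ester carbonyl and dehydration, is the classical oxalate route to chromone-2-carboxylates and is known for α-substituted o-hydroxyaryl ketones; catalytic acid without a protic co-solvent is chosen to spare the MOM acetals.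

Step 5
Reactants: 9 ethyl 5,7-bis(methoxymethoxy)-3,6,8-tris(3-methylbut-2-en-1-yl)-4-oxo-4H-chromene-2-carboxylate
Product: 10 2-(hydroxymethyl)-5,7-bis(methoxymethoxy)-3,6,8-tris(3-methylbut-2-en-1-yl)-4H-chromen-4-one
Conditions: NaBH4, EtOH–THF, 0 °C
Reagents that add atoms: none
Why: Chemoselective hydride reduction is expected because the C2 ester is activated by the ring oxygen and by conjugation with the pyranone, whereas the C4 carbonyl is a fully substituted vinylogous ester, as is known for chromone-2-carboxylates.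

Step 6
Reactants: 10 2-(hydroxymethyl)-5,7-bis(methoxymethoxy)-3,6,8-tris(3-methylbut-2-en-1-yl)-4H-chromen-4-one
Product: 11 5,7-bis(methoxymethoxy)-3,6,8-tris(3-methylbut-2-en-1-yl)-4-oxo-4H-chromene-2-carbaldehyde
Conditions: Dess–Martin periodinane, CH2Cl2, 0 °C → rt
Reagents that add atoms: none
Why: Dess–Martin oxidation of the primary alcohol should stop at the aldehyde under near-neutral conditions and leave the prenyl alkenes and the MOM acetals untouched.

Step 7
Reactants: 11 5,7-bis(methoxymethoxy)-3,6,8-tris(3-methylbut-2-en-1-yl)-4-oxo-4H-chromene-2-carbaldehyde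
Product: 12 2-ethynyl-5,7-bis(methoxymethoxy)-3,6,8-tris(3-methylbut-2-en-1-yl)-4H-chromen-4-one
Conditions: Me3SiCHN2 (1.2 equiv), LiN(i-Pr)2 (1.2 equiv), THF, −78 °C; 11, −78 → 0 °C; H2O
Reagents that add atoms: trimethylsilyldiazomethane, C[Si](C)(C)C=[N+]=[N-]
Why: In the Colvin rearrangement the lithiated silyldiazomethane adds to the aldehyde (much more electrophilic than the C4 carbonyl), Peterson-type loss of Me3SiOLi gives a diazoalkene, and loss of N2 with a 1,2-hydrogen shift gives the terminal alkyne in an aprotic medium free of nucleophiles that could add to the conjugated product.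

Step 8
Reactants: 13 tetronic acid
Product: 15 2,4-bis(tert-butyldimethylsilyloxy)furan, via 4-silyloxybutenolide 14 (not isolated)
Conditions: TBSOTf (2.2 equiv), Et3N (3 equiv), CH2Cl2, 0 °C → rt
Reagents that add atoms: tert-butyldimethylsilyl trifluoromethanesulfonate, CC(C)(C)[Si](C)(C)OS(=O)(=O)C(F)(F)F
Why: Double O-silylation should occur because the acidic enol is silylated first and the resulting butenolide is then enolized at C5 by the silyl triflate/amine pair (soft enolization, the standard silyl dienol ether route to 2-silyloxyfurans), which gives the aromatic furan.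

Step 9
Reactants: 12 2-ethynyl-5,7-bis(methoxymethoxy)-3,6,8-tris(3-methylbut-2-en-1-yl)-4H-chromen-4-one; 15 2,4-bis(tert-butyldimethylsilyloxy)furan
Product: 17 2-[2,4-bis(tert-butyldimethylsilyloxy)-5-hydroxyphenyl]-5,7-bis(methoxymethoxy)-3,6,8-tris(3-methylbut-2-en-1-yl)-4H-chromen-4-one, via 7-oxanorbornadiene cycloadduct 16 (not isolated)
Conditions: 15 (2.5 equiv), PhMe (1 M), 80 °C, Ar, sealed tube
Reagents that add atoms: none
Why: Furan 15 is a cyclic 1,3-dioxygenated diene of very high HOMO energy, and the ethynyl group of 12 is electron-poor because it extends the pyranone enone from its β-carbon C2, so a normal-demand Diels–Alder reaction across the triple bond should form C1'–C2' and C5'–C6' and close the six-membered carbocycle by intermolecular [4+2] cycloaddition to give 16. In 16 the bridgehead C2' is a silyl ketal, so its bond to the bridge oxygen breaks to a silyloxy-stabilized cation, the bridge oxygen is kept by C5', and removal of the C5' hydrogen aromatizes ring B to the C5' phenol with silyl ethers at C2' and C4'. The closest known reaction type is the Diels–Alder reaction of 2-silyloxyfurans with acetylenic esters and ketones, which opens in the same way to hydroquinone mono-ethers. The selectivity required is regiochemical: the largest HOMO coefficient sits on furan C5 (the free α-carbon beside the 4-silyloxy carbon) and the largest LUMO coefficient on the CH terminus of the alkyne, so these atoms join as C5'–C6' and the silyl ketal carbon becomes C2' next to the chromone; a stepwise Michael-type first bond between the same atoms leads to the same ring. Chemoselectivity comes from the substrate, since the alkyne is the only unhindered electron-poor π bond (the prenyl alkenes are electron-rich, the pyranone C2=C3 bond is tetrasubstituted) and both ring A hydroxyls are capped so that no acidic proton destroys the silyl ketene acetal. No stereocentre persists, because the two bridgehead centres of racemic 16 are lost on aromatization.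

Step 10
Reactants: 17 2-[2,4-bis(tert-butyldimethylsilyloxy)-5-hydroxyphenyl]-5,7-bis(methoxymethoxy)-3,6,8-tris(3-methylbut-2-en-1-yl)-4H-chromen-4-one
Product: 18 5,7-bis(methoxymethoxy)-2-(2,4,5-trihydroxyphenyl)-3,6,8-tris(3-methylbut-2-en-1-yl)-4H-chromen-4-one
Conditions: Bu4NF (2.2 equiv), AcOH (2.5 equiv), degassed THF, 0 °C, Ar
Reagents that add atoms: none
Why: Fluoride-induced cleavage of aryl silyl ethers (Si–F bond formation) is fast at 0 °C, the acetic acid buffer keeps the hydroxyhydroquinone protonated and thus less prone to oxidation, and MOM acetals are inert to fluoride.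

Step 11
Reactants: 18 5,7-bis(methoxymethoxy)-2-(2,4,5-trihydroxyphenyl)-3,6,8-tris(3-methylbut-2-en-1-yl)-4H-chromen-4-one
Product: 19 5,7-dihydroxy-2-(2,4,5-trihydroxyphenyl)-3,6,8-tris(3-methylbut-2-en-1-yl)-4H-chromen-4-one (CNP0243236.0)
Conditions: HCl (1 M in degassed MeOH), rt → 40 °C, Ar
Reagents that add atoms: none
Why: Acid-catalysed transacetalization of the two MOM acetals to the solvent methanol frees the C5 and C7 hydroxyls; dilute acid, mild temperature and exclusion of air are chosen so that the prenyl alkenes do not add to neighbouring phenols and the trihydroxyphenyl ring is not oxidized.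

Compound list
1 | 2,4,6-trihydroxyacetophenone | CC(=O)c1c(O)cc(O)cc1O | starting material
2 | prenyl bromide (1-bromo-3-methylbut-2-ene) | CC(C)=CCBr | starting material
3 | 3,5-diprenyl-2,4,6-trihydroxyacetophenone | CC(=O)c1c(O)c(CC=C(C)C)c(O)c(CC=C(C)C)c1O | intermediate
4 | 1-[2-hydroxy-4,6-bis(methoxymethoxy)-3,5-bis(3-methylbut-2-en-1-yl)phenyl]ethan-1-one | CC(=O)c1c(O)c(CC=C(C)C)c(OCOC)c(CC=C(C)C)c1OCOC | intermediate
5 | 1-[2-hydroxy-4,6-bis(methoxymethoxy)-3,5-bis(3-methylbut-2-en-1-yl)phenyl]-5-methylhex-4-en-1-one | CC(C)=CCCC(=O)c1c(O)c(CC=C(C)C)c(OCOC)c(CC=C(C)C)c1OCOC | intermediate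
6 | diethyl oxalate | CCOC(=O)C(=O)OCC | starting material
7 | ethyl 4-[2-hydroxy-4,6-bis(methoxymethoxy)-3,5-diprenylphenyl]-3-(3-methylbut-2-en-1-yl)-2,4-dioxobutanoate (racemic, enolizable) | CCOC(=O)C(=O)C(CC=C(C)C)C(=O)c1c(O)c(CC=C(C)C)c(OCOC)c(CC=C(C)C)c1OCOC | intermediate (not isolated)
8 | ethyl 2-hydroxy-5,7-bis(methoxymethoxy)-3,6,8-triprenyl-4-oxochromane-2-carboxylate (mixture of diastereomers) | CCOC(=O)C1(O)Oc2c(CC=C(C)C)c(OCOC)c(CC=C(C)C)c(OCOC)c2C(=O)C1CC=C(C)C | intermediate (not isolated)
9 | ethyl 5,7-bis(methoxymethoxy)-3,6,8-tris(3-methylbut-2-en-1-yl)-4-oxo-4H-chromene-2-carboxylate | CCOC(=O)c1oc2c(CC=C(C)C)c(OCOC)c(CC=C(C)C)c(OCOC)c2c(=O)c1CC=C(C)C | intermediate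
10 | 2-(hydroxymethyl)-5,7-bis(methoxymethoxy)-3,6,8-tris(3-methylbut-2-en-1-yl)-4H-chromen-4-one | OCc1oc2c(CC=C(C)C)c(OCOC)c(CC=C(C)C)c(OCOC)c2c(=O)c1CC=C(C)C | intermediate
11 | 5,7-bis(methoxymethoxy)-3,6,8-tris(3-methylbut-2-en-1-yl)-4-oxo-4H-chromene-2-carbaldehyde | O=Cc1oc2c(CC=C(C)C)c(OCOC)c(CC=C(C)C)c(OCOC)c2c(=O)c1CC=C(C)C | intermediate
12 | 2-ethynyl-5,7-bis(methoxymethoxy)-3,6,8-tris(3-methylbut-2-en-1-yl)-4H-chromen-4-one | C#Cc1oc2c(CC=C(C)C)c(OCOC)c(CC=C(C)C)c(OCOC)c2c(=O)c1CC=C(C)C | intermediate
13 | tetronic acid (furan-2,4(3H,5H)-dione) | O=C1CC(=O)CO1 | starting material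
14 | 4-(tert-butyldimethylsilyloxy)furan-2(5H)-one | CC(C)(C)[Si](C)(C)OC1=CC(=O)OC1 | intermediate (not isolated)
15 | 2,4-bis(tert-butyldimethylsilyloxy)furan | CC(C)(C)[Si](C)(C)Oc1cc(O[Si](C)(C)C(C)(C)C)co1 | intermediate
16 | 7-oxanorbornadiene cycloadduct: 1,3-bis(tert-butyldimethylsilyloxy)-7-oxabicyclo[2.2.1]hepta-2,5-diene bearing the chromon-2-yl group on C6 (racemic, bridgehead configuration fixed by the bicycle) | CC(C)(C)[Si](C)(C)OC1=CC2(O[Si](C)(C)C(C)(C)C)OC1C=C2c1oc2c(CC=C(C)C)c(OCOC)c(CC=C(C)C)c(OCOC)c2c(=O)c1CC=C(C)C | intermediate (not isolated)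
17 | 2-[2,4-bis(tert-butyldimethylsilyloxy)-5-hydroxyphenyl]-5,7-bis(methoxymethoxy)-3,6,8-tris(3-methylbut-2-en-1-yl)-4H-chromen-4-one | CC(C)=CCc1c(OCOC)c(CC=C(C)C)c2oc(-c3cc(O)c(O[Si](C)(C)C(C)(C)C)cc3O[Si](C)(C)C(C)(C)C)c(CC=C(C)C)c(=O)c2c1OCOC | intermediate
18 | 5,7-bis(methoxymethoxy)-2-(2,4,5-trihydroxyphenyl)-3,6,8-tris(3-methylbut-2-en-1-yl)-4H-chromen-4-one | CC(C)=CCc1c(OCOC)c(CC=C(C)C)c2oc(-c3cc(O)c(O)cc3O)c(CC=C(C)C)c(=O)c2c1OCOC | intermediate
19 | 5,7-dihydroxy-2-(2,4,5-trihydroxyphenyl)-3,6,8-tris(3-methylbut-2-en-1-yl)-4H-chromen-4-one | CC(C)=CCc1c(O)c(CC=C(C)C)c2oc(-c3cc(O)c(O)cc3O)c(CC=C(C)C)c(=O)c2c1O | target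

Total step count: 11. Longest linear sequence: 10 steps (steps 1 to 7, then 9, 10 and 11); step 8 is a one-step branch.

Steps most likely to fail

1. Step 9. The cycloaddition may be too slow for an alkyne that is activated only through the pyranone double bond, so that thermal decay or protodesilylation of the furan wins; a first bond at furan C5 may also be followed by silyl transfer, not by ring closure. The fallback builds ring B by acyl transfer. It sets out from ketone 5 and rejoins the route at target 19. Commercial 2,4,5-trihydroxybenzaldehyde would be protected (MOMCl, NaH, DMF) to 2,4,5-tris(methoxymethoxy)benzaldehyde F1 and oxidized under Pinnick conditions (NaClO2, NaH2PO4, 2-methylbut-2-ene) to 2,4,5-tris(methoxymethoxy)benzoic acid F2. Esterification of the phenol of 5 (EDC·HCl, DMAP, CH2Cl2) would give the aryl 2,4,5-tris(methoxymethoxy)benzoate F3. Baker–Venkataraman rearrangement (KOt-Bu, THF, 0 °C) would give the 2-prenyl-1,3-diketone F4. Mild cyclodehydration (TsOH cat., PhMe, 4 Å MS) would give the 5,7,2',4',5'-pentakis(methoxymethoxy)flavone F5, and HCl in degassed MeOH would then remove all five acetals to give 19.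

2. Step 4. C-acylation of the hindered, α-branched enolate may stay incomplete, and the acid used for dehydration may strip the C5 MOM group or promote addition of the free phenol to the neighbouring prenyl alkene. The fallback makes the C–C bond intramolecularly and dehydrates without Brønsted acid. It sets out from 5 and rejoins at 9. Acylation of the phenol of 5 with ethyl chlorooxoacetate in pyridine would give the aryl ethyl oxalate F6. KOt-Bu in THF would trigger a Baker–Venkataraman-type O-to-C acyl shift to the salt of 7, which closes to 8. Trifluoroacetic anhydride/pyridine would then acylate the hemiketal hydroxyl, and E1cB loss of trifluoroacetate would give 9.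

3. Step 7. The lithiated diazo reagent may attack the pyranone (conjugate addition at C2 with ring opening, or addition at C4), or the hydrate-prone aldehyde may decompose under base before homologation. The fallback replaces the diazo chemistry by olefination and elimination. It sets out from 11 and rejoins at 12. Wittig bromomethylenation with Ph3P=CHBr (from (bromomethyl)triphenylphosphonium bromide and KOt-Bu, THF, −78 °C) would give the (Z)-2-(2-bromovinyl)chromone F7. Dehydrobromination with a further equivalent of KOt-Bu (or with Bu4NF in DMF) would give 12.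

Further compounds
F1 | step 9 | 2,4,5-tris(methoxymethoxy)benzaldehyde | COCOc1cc(OCOC)c(OCOC)cc1C=O
F2 | step 9 | 2,4,5-tris(methoxymethoxy)benzoic acid | COCOc1cc(OCOC)c(OCOC)cc1C(=O)O
F3 | step 9 | 3,5-bis(methoxymethoxy)-2-(5-methylhex-4-enoyl)-4,6-bis(3-methylbut-2-en-1-yl)phenyl 2,4,5-tris(methoxymethoxy)benzoate | CC(C)=CCCC(=O)c1c(OC(=O)c2cc(OCOC)c(OCOC)cc2OCOC)c(CC=C(C)C)c(OCOC)c(CC=C(C)C)c1OCOC
F4 | step 9 | 1-[2-hydroxy-4,6-bis(methoxymethoxy)-3,5-diprenylphenyl]-2-(3-methylbut-2-en-1-yl)-3-[2,4,5-tris(methoxymethoxy)phenyl]propane-1,3-dione (racemic) | CC(C)=CCC(C(=O)c1cc(OCOC)c(OCOC)cc1OCOC)C(=O)c1c(O)c(CC=C(C)C)c(OCOC)c(CC=C(C)C)c1OCOC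
F5 | step 9 | 5,7-bis(methoxymethoxy)-2-[2,4,5-tris(methoxymethoxy)phenyl]-3,6,8-tris(3-methylbut-2-en-1-yl)-4H-chromen-4-one | CC(C)=CCc1c(OCOC)c(CC=C(C)C)c2oc(-c3cc(OCOC)c(OCOC)cc3OCOC)c(CC=C(C)C)c(=O)c2c1OCOC
F6 | step 4 | ethyl 3,5-bis(methoxymethoxy)-2-(5-methylhex-4-enoyl)-4,6-bis(3-methylbut-2-en-1-yl)phenyl oxalate | CCOC(=O)C(=O)Oc1c(CC=C(C)C)c(OCOC)c(CC=C(C)C)c(OCOC)c1C(=O)CCC=C(C)C
F7 | step 7 | 2-[(Z)-2-bromovinyl]-5,7-bis(methoxymethoxy)-3,6,8-tris(3-methylbut-2-en-1-yl)-4H-chromen-4-one | Br/C=C\c1oc2c(CC=C(C)C)c(OCOC)c(CC=C(C)C)c(OCOC)c2c(=O)c1CC=C(C)C
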